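(The constants used here are those of an exercise; the run is a simulation.)

5 questions stand on one charge put through 4 vessels.

| flask | starting material | coupling partner | free catalyst | time | remark |
|---|---|---|---|---|---|
| Saturday's | 10 mM | 10.0 mM (fed, over 6.00 min) | 0.25 mM | 12 min | all but coupling partner at the start; coupling partner goes in evenly over 6.00 min, the run ends at 12 min |
| Friday's | 10 mM | 10.0 mM | 0.25 mM |  | one stirred flow tank at steady state, fed with the mixture as stated, mean residence time 12 min |
| Tuesday's | 10 mM | 10.0 mM | 0.25 mM |  | one stirred flow tank at steady state, fed with the mixture as stated, mean residence time 60.0 min |
| Wednesday's | 10 mM | 10.0 mM | 0.25 mM | 12 min | a closed flask charged with all of it at once and left for 12 min |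

    catalyst intermediate C → free catalyst + target (k1 = 4.2 s⁻¹)
    coupling partner + free catalyst → catalyst intermediate A (k2 = 82 L mol⁻¹ s⁻¹)
    starting material + catalyst intermediate B → catalyst intermediate C (k3 = 640 L mol⁻¹ s⁻¹)
    catalyst intermediate A → catalyst intermediate B (k4 = 0.044 s⁻¹)
    target → over-reaction product (k5 = 2.5 × 10⁻⁴ s⁻¹)

- the stated concentrations are those of everything mixed, before any reaction; amounts are the same in each set-up
- the feed brings no volume worth counting
- run time (Saturday's): 12 min

- the set-up with the highest amount of target at the outlet or at the end, in percent of the starting material put in ("none" if the first two lie within 2 percentage points) (Saturday's / Friday's / Tuesday's / Wednesday's / none)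
- amount of target at the outlet or at the end, in percent of the starting material put in, Saturday's
- amount of target at the outlet or at the end, in percent of the starting material put in, Friday's
- amount of target at the outlet or at the end, in percent of the starting material put in, Tuesday's
- amount of target at the outlet or at the end, in percent of the starting material put in, Wednesday's

Two of us quarrelled over Wednesday's flask, charged at once. The first looked at the coupling partner: with free catalyst held at its charge, as if it never ran down, step 2 alone gives the partner a half-life of 0.56 min, far shorter than the 12 min of the run. So he took conversion as whole and early, with the run's length spent on over-reaction, and he put target at 83.5 % of the starting material charged.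

I looked at where the catalyst waits. Each turn passes step 4 in about 22.7 s, the rate-limiting step, because that wait is longer than the others at full charge. The turnover ceiling, the share of the charge that the whole catalyst can pass per minute while all of it waits at that step, is 0.0660 min⁻¹. Over 12 min in Wednesday's flask that allows 79.2 %.

The correction needs computing by itself. At full charge the wait at step 2 is 0.0537 of the wait at step 4, and it grows as one over the share of partner left. Summed down to a share f left, it costs that figure times ln(1/f) of the charge. With f from the uncorrected reckoning, that is 8.43 %, so I reckon conversion in Wednesday's flask at 70.8 %. If target is taken as made steadily, it has on average lived half the run, so I take off a share of 9.00 %. My figure for Wednesday's is 64.4 %.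

The forecast names Wednesday's as best, with 62.5 % there, lower than my figure, and 60 %, 55.9 % and 51.3 % for Saturday's, Friday's and Tuesday's, holding that “anything that keeps the coupling partner low (slow feeding, or back-mixing in a flow tank) costs turnover rate”.

The simulation gives 64.5 % for Wednesday's, above Saturday's 60.0 %, Friday's 55.7 % and Tuesday's 51.2 %, with 6.09 % of the charge as over-reaction product in Wednesday's flask. The first view has its region in Tuesday's tank. There the ceiling over 60.0 min comes to 3.96 times the charge, and the balance of a steady tank then puts the partner share left at about 1.81 %, below the 5.37 % at which the waits at steps 2 and 4 are equal. Dividing by one plus k5 times the residence time gives 51.7 % for Tuesday's tank, where over-reaction product stands at 46.1 %.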